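The readings come from a simulation for substances that don't exist, and the scatter is random.

I read the east flask at 1.50 min and again at 10.0 min. Between those readings the complexes I could see lost 32.0% of the charge. I took that loss as capture, with one capture agent used for each complex lost. The east charges of starting complex and capture agent were equal, so I took the free share of capture agent at a reading as the share of complexes still seen.

Capture needs complex with one exchanged and capture agent together, so I took its rate as following their product. I summed that product over the east readings from 1.50 min to 10.0 min and set it against the loss. At the charged capture agent this gave 1.88 min. I called this the capture half-life: the pseudo-first-order half-life of complex with one exchanged against capture agent held at 1 mM. It is a value read from readings that scatter by 0.5 percentage points.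

| setting | east | west | Friday's | Tuesday's | Sunday's |
|---|---|---|---|---|---|
| starting complex | 1 mM | 1 mM | 1.0 mM | 1.0 mM | 1.0 mM |
| incoming ligand | 0.65 mM | 6.2 mM | 0.500 mM | 2.00 mM | 4.00 mM |
| capture agent | 1 mM | 1 mM | 1.00 mM | 1.00 mM | 1.00 mM |
| remark | run made earlier | run made earlier |  |  |  |
| time |  |  | 15 min | 15 min | 15 min |

| run | time / min | complex with one exchanged / % | complex with two exchanged / % | starting complex / % |
|---|---|---|---|---|
| east | 0.833 | 32.1 | 5.2 | 49.5 |
| east | 1.50 | 28.0 | 3.3 | 46.9 |
| east | 3.00 | 22.2 | 2.0 | 43.8 |
| east | 6.00 | 14.5 | 1.1 | 40.4 |
| east | 10.0 | 8.7 | 0.2 | 37.3 |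
| west | 1.00 | 12.1 | 15.9 | 1.3 |
| west | 2.50 | 18.9 | 16.3 | 4.2 |
| west | 5.00 | 18.3 | 15.1 | 5.4 |
| west | 8.00 | 17.7 | 11.0 | 5.2 |
| west | 10.0 | 16.4 | 10.2 | 5.5 |

(standard deviation of a reading: 0.5 percentage points)

- final complex with one exchanged, as a percentage of the starting complex charged, for each flask in turn (Friday's, Tuesday's, Sunday's)

Friday's flask got 0.500 mM of incoming ligand, less than its 1.00 mM of capture agent. I counted one incoming ligand for each capture, so I reckoned that capture agent in Friday's flask stayed above 0.500 mM. At that floor the capture half-life stretched to 3.76 min, still shorter than the 15 min of the run. I started from the whole ligand charge as complex with one exchanged and let it fall at that slower pace. My rough estimate for Friday's was 3.15%. I reckoned nothing for Tuesday's or Sunday's.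

The forecast gave 2.5%, 12% and 14%, on the view that “Capture then slowly drains the one-exchanged complex”. Its Friday's value stood below my estimate.

The flasks gave 2.03%, 12.4% and 13.3%, and the forecast held within its margin on each. Sunday's flask also held 10.9% of complex with three exchanged at the end.

    starting complex + incoming ligand ⇌ leaving ligand + complex with one exchanged (K = 14.0, k = 390 /M/s)
    complex with one exchanged + incoming ligand ⇌ leaving ligand + complex with two exchanged (K = 2.90, k = 210 /M/s)
    complex with two exchanged + incoming ligand ⇌ leaving ligand + complex with three exchanged (K = 9.30, k = 320 /M/s)
    complex with one exchanged + capture agent → trapped intermediate (k = 6.60 /M/s)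
    2 incoming ligand → homo dimer (k = 6.70 /M/s)

I put the capture half-life of 1.88 min to Sunday's flask, using the amounts of complex with one exchanged and capture agent at 7.50 min and 15.0 min. It gave an estimated gain of 20.7% of trapped intermediate over that stretch. Sunday's trapped intermediate went from 42.3% to 63.3%.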